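**Plan**

1. Numbering: C1 is the tertiary carbinol bearing C7 (CH2OBz), C2=C3 is the alkene, C4 is the benzoate carbon, and C5 and C6 are the secondary carbinols (C6 bonded to C1). The upper face is the one carrying O4 and O5.
2. Cuts, in retrosynthetic order: O4–benzoyl; C2=C3 back to a C2 ketone; the C1–O and C6–O bonds together (syn-dihydroxylation of a C1=C6 enone); O7–benzoyl; C1–C7 (Morita–Baylis–Hillman union with formaldehyde).
3. What remains is a cyclohexenone 4,5-acetonide. It is reached from (−)-quinic acid by reducing its lactone, cleaving off the carboxyl carbon and eliminating the C5 hydroxyl.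
4. Enabling feature: the cis,trans O4/O5/O6 array on C4–C5–C6 is the C3–C4–C5 triol of quinic acid, and C1 is the ring carbon next to the old carboxyl-bearing carbon (now C2). A dioxolane ring cis-fused at C4/C5 therefore stands allylic to the C1=C6 bond of the intact six-membered ring and blocks its upper face.
5. Forward order: the carbocycle is present throughout and none is formed. C7 is joined first, then O1/O6 are added, then the C2 ketone (enolisable only toward C3) becomes the alkene. O4 is benzoylated last, while a butane-2,3-diacetal holds the trans O5/O6 pair.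
6. Stereochemistry: C4 and C5 come from the chiral pool. C6 and C1 arise by substrate control, both oxygens entering the lower face anti to the dioxolane.

Key step: step 7

Assumption: steps 1–4 use the numbering of quinic acid and all later text the target numbering; the correspondence is quinic C1→C2, C2→C3, C3→C4, C4→C5, C5→C6, C6→C1.

**Step 1**
Reactants: 1 (−)-quinic acid, (1S,3R,4S,5R)-1,3,4,5-tetrahydroxycyclohexane-1-carboxylic acid
Product: 2 3,4-O-isopropylidenequinic acid 1,5-lactone (dioxolane on the cis C3/C4 diol; γ-lactone from the carboxyl group to O5)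
Conditions: Me2C(OMe)2, TsOH·H2O (cat.), acetone, reflux
Reagents that add atoms: 2,2-dimethoxypropane, COC(C)(C)OC
Why: Acid-catalysed acetonide formation with concurrent lactonisation: transketalisation selects the only cis-vicinal diol (O3/O4), the C5 hydroxyl lies cis to the carboxyl group across the ring and closes the γ-lactone, and no C–O bond at a stereocentre is broken.

**Step 2**
Reactants: 2 3,4-O-isopropylidenequinic acid 1,5-lactone
Product: 3 1-(hydroxymethyl)-3,4-O-isopropylidenecyclohexane-1,3,4,5-tetrol (ring configuration of 1 unchanged)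
Conditions: NaBH4, EtOH, 0 °C to rt
Reagents that add atoms: none
Why: Hydride reduction of a lactone: the α-hydroxy γ-lactone is electrophilic enough for NaBH4 to carry it through to the primary alcohol, which frees O5 and creates the C1 glycol while the acetonide and the stereocentres are untouched.

**Step 3**
Reactants: 3 1-(hydroxymethyl)-3,4-O-isopropylidenecyclohexane-1,3,4,5-tetrol
Product: 4 (3R,4S,5R)-3-hydroxy-4,5-(isopropylidenedioxy)cyclohexan-1-one
Conditions: NaIO4, aq NaH2PO4/Na2HPO4 (pH 6–7), 0 °C to rt
Reagents that add atoms: none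
Why: Periodate glycol cleavage (Malaprade reaction): the tertiary C1 hydroxyl and the CH2OH group form the only free vicinal diol, so the former carboxyl carbon is excised as a one-carbon fragment and C1 becomes a ketone, O5 having no free vicinal partner.

**Step 4**
Reactants: 4 (3R,4S,5R)-3-hydroxy-4,5-(isopropylidenedioxy)cyclohexan-1-one
Product: 6 (4S,5R)-4,5-(isopropylidenedioxy)cyclohex-2-en-1-one, via mesylate 5 (not isolated)
Conditions: MsCl, Et3N, CH2Cl2, 0 °C
Reagents that add atoms: methanesulfonyl chloride, CS(=O)(=O)Cl (retained in 5 only)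
Why: Mesylation followed by E1cB elimination: once O5 is sulfonylated Et3N removes an acidic C6 proton and methanesulfonate, a far better leaving group than the acetonide oxygen β to the ketone on the other side, departs to give the conjugated enone with both remaining stereocentres intact.

**Step 5**
Reactants: 6 (4S,5R)-4,5-(isopropylidenedioxy)cyclohex-2-en-1-one; 7 formaldehyde (37% aqueous solution)
Product: 8 (4S,5R)-2-(hydroxymethyl)-4,5-(isopropylidenedioxy)cyclohex-2-en-1-one
Conditions: 37% aq HCHO, DMAP (20 mol %), THF/H2O, rt
Reagents that add atoms: formaldehyde 7, C=O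
Why: Morita–Baylis–Hillman reaction: reversible conjugate addition of DMAP makes the α-carbon (C1 of the target) nucleophilic toward formaldehyde and loss of DMAP restores the enone, a nearly neutral aqueous protocol established for cyclohexenones that spares the base-sensitive γ,δ-dioxygenated system and forms no stereocentre.

**Step 6**
Reactants: 8 (4S,5R)-2-(hydroxymethyl)-4,5-(isopropylidenedioxy)cyclohex-2-en-1-one; 9 benzoyl chloride
Product: 10 (4S,5R)-2-(benzoyloxymethyl)-4,5-(isopropylidenedioxy)cyclohex-2-en-1-one
Conditions: BzCl, pyridine, CH2Cl2, 0 °C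
Reagents that add atoms: benzoyl chloride 9, O=C(Cl)c1ccccc1
Why: Esterification of a primary allylic alcohol with an acid chloride: pyridine alone serves as base and acyl carrier at 0 °C so that no stronger nucleophile attacks the 2-(acyloxymethyl)enone in an SN2' sense.

**Step 7**
Reactants: 10 (4S,5R)-2-(benzoyloxymethyl)-4,5-(isopropylidenedioxy)cyclohex-2-en-1-one
Product: 12 (2S,3S,4S,5R)-2-(benzoyloxymethyl)-2,3-dihydroxy-4,5-(isopropylidenedioxy)cyclohexan-1-one, via osmate ester 11 (not isolated)
Conditions: OsO4 (5 mol %), NMO (1.5 equiv), citric acid (0.75 equiv), t-BuOH/H2O 1:1, rt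
Reagents that add atoms: osmium tetroxide, O=[Os](=O)(=O)=O (oxygen carrier, osmium retained in 11 only); N-methylmorpholine N-oxide, C[N+]1([O-])CCOCC1; water, O
Why: OsO4 adds suprafacially across C1=C6 by [3+2] cycloaddition to give the hexavalent-osmium glycolate 11, which water hydrolyses to 12 while NMO returns the metal to its octavalent state. The closest known reaction type is the catalytic OsO4/NMO syn-dihydroxylation of cyclic allylic ethers and 4-alkoxycyclohexenones, which places the diol anti to the allylic oxygen. No ring of 12 is closed in this step, the five-membered osmium chelate of 11 being only transient. One-face delivery makes O1 and O6 cis, and the dioxolane cis-fused at C4/C5, through its allylic C5–O bond and its inward-pointing methyl group, closes the upper face, so both oxygens enter from below: C6–O becomes trans to C5–O (3S in the name of 12) and the quaternary C1 carries OH down and C7 up (2S). Facial selectivity is the only selectivity needed, since C1=C6 is the sole alkene and both of its carbons receive oxygen. Because a conjugated trisubstituted alkene reacts slowly, citric acid is added to keep osmium turning over with the electron-poor substrate and to protonate the N-methylmorpholine released, which could otherwise displace the allylic benzoate or start β-elimination of O4 in the product ketone.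

**Step 8**
Reactants: 12 (2S,3S,4S,5R)-2-(benzoyloxymethyl)-2,3-dihydroxy-4,5-(isopropylidenedioxy)cyclohexan-1-one
Product: 13 (2S,3S,4R,5R)-2-(benzoyloxymethyl)-2,3:4,5-bis(isopropylidenedioxy)cyclohexan-1-one (new dioxolane on O1/O6 on the lower face; O4/O5 dioxolane on the upper face)
Conditions: Me2C(OMe)2, PPTS (cat.), CH2Cl2, rt
Reagents that add atoms: 2,2-dimethoxypropane, COC(C)(C)OC
Why: Acid-catalysed acetonide formation (transketalisation) on the cis C1/C6 diol gives a cis-fused dioxolane, masks the tertiary ketol and the β-hydroxyl against retro-aldol cleavage and acyl shift in the basic step to come, and creates no stereocentre.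

**Step 9**
Reactants: 13 (2S,3S,4R,5R)-2-(benzoyloxymethyl)-2,3:4,5-bis(isopropylidenedioxy)cyclohexan-1-one
Product: 15 C2 enol triflate of 13 (C2=C3 double bond; both dioxolanes kept), via potassium enolate 14 (not isolated)
Conditions: N-(5-chloro-2-pyridyl)triflimide premixed with 13, KN(SiMe3)2 added dropwise, THF, −78 °C
Reagents that add atoms: N-(5-chloro-2-pyridyl)bis(trifluoromethanesulfonimide), O=S(=O)(N(c1ccc(Cl)cn1)S(=O)(=O)C(F)(F)F)C(F)(F)F; KN(SiMe3)2, C[Si](C)(C)[N-][Si](C)(C)C.[K+] (potassium retained in 14 only)
Why: Kinetic enolisation and O-sulfonylation (enol triflate synthesis): C1 is quaternary, so the amide base can deprotonate only C3, and adding it to the ketone already mixed with the triflimide traps enolate 14 at −78 °C before it can expel O4 or attack the benzoate.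

**Step 10**
Reactants: 15 C2 enol triflate of 13
Product: 16 1,6:4,5-di-O-isopropylidene-protected 1-(benzoyloxymethyl)cyclohex-2-ene-1,4,5,6-tetrol (O1/O6 on the lower face, O4/O5 on the upper face)
Conditions: Pd(OAc)2 (5 mol %), PPh3 (10 mol %), HCO2H, Et3N, DMF, 60 °C
Reagents that add atoms: none
Why: Palladium-catalysed formate reduction of an enol triflate: zerovalent palladium generated in situ inserts into the C2–OTf bond, formate replaces triflate and loses CO2, and reductive elimination delivers C2–H, while the amine-buffered medium leaves the acetonides, the benzoate and all four stereocentres alone.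

**Step 11**
Reactants: 16 1,6:4,5-di-O-isopropylidene-protected 1-(benzoyloxymethyl)cyclohex-2-ene-1,4,5,6-tetrol
Product: 18 O5,O6-[(2S,3S)-2,3-dimethoxybutane-2,3-diyl] acetal of the tetraol (C1–OH and C4–OH free; O7 benzoate kept), via tetraol 17 (not isolated)
Conditions: CSA (cat.), MeOH, 40 °C; then butane-2,3-dione, HC(OMe)3, reflux
Reagents that add atoms: butane-2,3-dione, CC(=O)C(C)=O; trimethyl orthoformate, COC(OC)OC; methanol, CO
Why: Acid-catalysed ketal exchange under thermodynamic control: methanolysis strips both acetonides to 17 and butane-2,3-diacetal formation then selects the only trans-diequatorial diol (O5/O6), as it does in the quinate and shikimate series, the two new acetal centres being fixed as S,S by the double anomeric effect (both methoxy groups axial and both methyl groups equatorial on a trans-fused chair dioxane).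

**Step 12**
Reactants: 18 O5,O6-butane-2,3-diacetal diol; 9 benzoyl chloride
Product: 19 O4-benzoate of 18 (C1–OH free)
Conditions: BzCl, pyridine, DMAP (cat.), CH2Cl2, 0 °C to rt
Reagents that add atoms: benzoyl chloride 9, O=C(Cl)c1ccccc1
Why: Selective esterification with an acid chloride: with O5 and O6 locked only the secondary allylic C4–OH and the tertiary C1–OH remain, the secondary one is acylated with retention at C4, and any O7 benzoate lost to methanol in step 11 would be restored in the same operation.

**Step 13**
Reactants: 19 O4-benzoate of 18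
Product: 20 [(1S,4R,5S,6S)-4-(benzoyloxy)-1,5,6-trihydroxycyclohex-2-en-1-yl]methyl benzoate (target)
Conditions: TFA/H2O 9:1, CH2Cl2, 0 °C to rt
Reagents that add atoms: none
Why: Acidic acetal hydrolysis: aqueous TFA cleaves the diacetal at its acetal carbons, so the C5–O and C6–O bonds and their configuration persist, and the acidic medium keeps the base-promoted O4 to O5 benzoyl shift slow.

**Compound list**

1 | (−)-quinic acid | O=C(O)[C@]1(O)C[C@@H](O)[C@@H](O)[C@H](O)C1 | starting material
2 | 3,4-O-isopropylidenequinic acid 1,5-lactone | O=C1O[C@@H]2C[C@@]1(O)C[C@H]1OC(C)(C)O[C@H]12 | intermediate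
3 | 1-(hydroxymethyl)-3,4-O-isopropylidenecyclohexane-1,3,4,5-tetrol | OC[C@@]1(O)C[C@@H](O)[C@@H]2OC(C)(C)O[C@@H]2C1 | intermediate
4 | (3R,4S,5R)-3-hydroxy-4,5-(isopropylidenedioxy)cyclohexan-1-one | O=C1C[C@@H](O)[C@@H]2OC(C)(C)O[C@@H]2C1 | intermediate
5 | 3-O-mesylate of 4 | O=C1C[C@@H](OS(C)(=O)=O)[C@@H]2OC(C)(C)O[C@@H]2C1 | intermediate
6 | (4S,5R)-4,5-(isopropylidenedioxy)cyclohex-2-en-1-one | O=C1C=C[C@@H]2OC(C)(C)O[C@@H]2C1 | intermediate
7 | formaldehyde | C=O | starting material
8 | (4S,5R)-2-(hydroxymethyl)-4,5-(isopropylidenedioxy)cyclohex-2-en-1-one | OCC1=C[C@@H]2OC(C)(C)O[C@@H]2CC1=O | intermediate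
9 | benzoyl chloride | O=C(Cl)c1ccccc1 | starting material
10 | (4S,5R)-2-(benzoyloxymethyl)-4,5-(isopropylidenedioxy)cyclohex-2-en-1-one | O=C(OCC1=C[C@@H]2OC(C)(C)O[C@@H]2CC1=O)c1ccccc1 | intermediate
11 | cyclic osmate ester of 10 (O1 and O6 on the lower face bound to OsO2) | O=C(OC[C@]12O[Os](=O)(=O)O[C@H]1[C@@H]1OC(C)(C)O[C@@H]1CC2=O)c1ccccc1 | intermediate
12 | (2S,3S,4S,5R)-2-(benzoyloxymethyl)-2,3-dihydroxy-4,5-(isopropylidenedioxy)cyclohexan-1-one | O=C(OC[C@]1(O)[C@@H](O)[C@@H]2OC(C)(C)O[C@@H]2CC1=O)c1ccccc1 | intermediate
13 | (2S,3S,4R,5R)-2-(benzoyloxymethyl)-2,3:4,5-bis(isopropylidenedioxy)cyclohexan-1-one | O=C(OC[C@]12OC(C)(C)O[C@H]1[C@@H]1OC(C)(C)O[C@@H]1CC2=O)c1ccccc1 | intermediate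
14 | potassium C2=C3 enolate of 13 | O=C(OC[C@]12OC(C)(C)O[C@H]1[C@@H]1OC(C)(C)O[C@@H]1C=C2[O-])c1ccccc1.[K+] | intermediate
15 | C2 enol triflate of 13 | O=C(OC[C@]12OC(C)(C)O[C@H]1[C@@H]1OC(C)(C)O[C@@H]1C=C2OS(=O)(=O)C(F)(F)F)c1ccccc1 | intermediate
16 | 1,6:4,5-di-O-isopropylidene-protected 1-(benzoyloxymethyl)cyclohex-2-ene-1,4,5,6-tetrol | O=C(OC[C@]12OC(C)(C)O[C@H]1[C@@H]1OC(C)(C)O[C@@H]1C=C2)c1ccccc1 | intermediate
17 | [(1S,4R,5R,6S)-1,4,5,6-tetrahydroxycyclohex-2-en-1-yl]methyl benzoate | O=C(OC[C@@]1(O)C=C[C@@H](O)[C@@H](O)[C@@H]1O)c1ccccc1 | intermediate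
18 | O5,O6-[(2S,3S)-2,3-dimethoxybutane-2,3-diyl] acetal of 17 | O=C(OC[C@@]1(O)C=C[C@@H](O)[C@H]2O[C@](C)(OC)[C@@](C)(OC)O[C@H]12)c1ccccc1 | intermediate
19 | O4-benzoate of 18 | O=C(OC[C@@]1(O)C=C[C@@H](OC(=O)c2ccccc2)[C@H]2O[C@](C)(OC)[C@@](C)(OC)O[C@H]12)c1ccccc1 | intermediate
20 | [(1S,4R,5S,6S)-4-(benzoyloxy)-1,5,6-trihydroxycyclohex-2-en-1-yl]methyl benzoate | O=C(OC[C@@]1(O)C=C[C@@H](OC(=O)c2ccccc2)[C@@H](O)[C@@H]1O)c1ccccc1 | target

**Totals**

Total step count: 13. Longest linear sequence: 13 steps (1 to 20).

**Steps most likely to fail**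

Step 9. The enolate may expel O4 (E1cB opening of the upper dioxolane) or take over the O7 benzoyl group before it is sulfonylated. The fallback uses no enolate and sets out from 13. The ketone is reduced (NaBH4, CeCl3·7H2O, MeOH, −40 °C) to the C2 carbinol F1, whose C2 configuration is irrelevant. This is dehydrated with methyl N-(triethylammoniosulfonyl)carbamate (Burgess reagent, toluene, 80 °C). The syn-elimination can only use a C3 hydrogen because C1 is quaternary. The sequence therefore comes back to the route at 16 and replaces steps 9 and 10.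

Step 7. Osmylation of the electron-poor alkene may be slow, and long reaction times could bring erosion of facial selectivity and displacement or migration of the benzoate. The fallback forms the same C1–O and C6–O bonds at a lower oxidation level of C2 and sets out from 10.
- Luche reduction (NaBH4, CeCl3·7H2O, MeOH, −78 °C) should deliver hydride to the open lower face and give the allylic alcohol F2 with its hydroxyl on the upper face.
- The alkene is then electron-richer and flanked by two upper-face allylic oxygens, so OsO4/NMO should hydroxylate the lower face to the triol F3.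
- Me2C(OMe)2/PPTS bridges the only cis pair (O1/O6) to give the bis-acetonide carbinol F4.
- Dess–Martin oxidation of C2–OH comes back to the route at 13.

Step 11. The preference for the trans O5/O6 pair may be incomplete, the O7 benzoate may undergo methanolysis, or the allylic carbinols may solvolyse in hot acidic methanol. The fallback needs no O5/O6 protection, takes its regiocontrol from stereoelectronic opening of an orthoester, and sets out from 16.
- 80% aqueous AcOH at 50 °C gives 17, now isolated.
- One equivalent of PhC(OMe)3 with CSA in MeCN at 0 °C should engage the less hindered secondary/secondary cis pair and give the cyclic C4/C5 orthobenzoate F5.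
- Brief treatment with aqueous AcOH should open it to the ester on the pseudoaxial oxygen, O4.
- This comes back to the route at 20 and replaces steps 12 and 13.

**Further compounds**

F1 | step 9 | C2 carbinol from reduction of 13 (either C2 epimer serves, C2 left undefined) | O=C(OC[C@]12OC(C)(C)O[C@H]1[C@@H]1OC(C)(C)O[C@@H]1CC2O)c1ccccc1
F2 | step 7 | (1S,4S,5R)-2-(benzoyloxymethyl)-4,5-(isopropylidenedioxy)cyclohex-2-en-1-ol | O=C(OCC1=C[C@@H]2OC(C)(C)O[C@@H]2C[C@@H]1O)c1ccccc1
F3 | step 7 | C2 carbinol analogue of 12 (C2–OH on the upper face, O1 and O6 on the lower face) | O=C(OC[C@]1(O)[C@@H](O)[C@@H]2OC(C)(C)O[C@@H]2C[C@@H]1O)c1ccccc1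
F4 | step 7 | C2 carbinol analogue of 13 with the hydroxyl on the upper face | O=C(OC[C@]12OC(C)(C)O[C@H]1[C@@H]1OC(C)(C)O[C@@H]1C[C@@H]2O)c1ccccc1
F5 | step 11 | O4,O5-(α-methoxybenzylidene) orthoester of 17 (epimers at the orthoester carbon) | O=C(OC[C@@]1(O)C=C[C@H]2OC(OC)(c3ccccc3)O[C@H]2[C@@H]1O)c1ccccc1
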